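The plan disconnects ring A of the chromone at C6–C7 and keeps ring B, the 4-pyranone, intact. It exploits the C4a=C8a double bond of ring B as the cis-locked central alkene of a hexatriene whose outer alkenes are a silyl enol ether (C5=C6) and an E-enamine (C8=C7). One thermal operation, a six-electron electrocyclization followed by loss of dimethylamine, forms C6–C7 and aromatizes ring A with the C5 oxygen already installed. The substrate for this step is a 6-pentadecyl-4-pyranone bearing a 1-(silyloxy)vinyl group on C3 and a 2-(dimethylamino)vinyl group on C2, built by an acylketene–enaminone pyranone annulation.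

Key step: step 6

Remark on the chemistry: chromone numbering is used for the ring A atoms (C4a and C8a are C3 and C2 of the pyranone); the target has no stereocentre, so only the E geometry of the enamine alkenes and a transient, uncontrolled C7 centre arise.

Step 1
Reactants: 1 palmitoyl chloride (hexadecanoyl chloride); 2 Meldrum's acid (2,2-dimethyl-1,3-dioxane-4,6-dione)
Product: 3 5-(1-hydroxyhexadecylidene)-2,2-dimethyl-1,3-dioxane-4,6-dione (palmitoyl Meldrum's acid, enol form)
Conditions: pyridine (2.2 equiv), CH2Cl2, 0 °C to rt; 1 M HCl wash
Reagents that add atoms: none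
Why: C-acylation of the acidic methylene of Meldrum's acid by an acid chloride with pyridine is the standard entry to acyl Meldrum's acids, and the product should be held as its hydrogen-bonded enol.

Step 2
Reactants: 4 acetylacetone (pentane-2,4-dione)
Product: 5 (E)-4-(pyrrolidin-1-yl)pent-3-en-2-one
Conditions: pyrrolidine (1.05 equiv), PhMe, reflux, Dean–Stark
Reagents that add atoms: pyrrolidine, C1CCNC1
Why: Condensation of a secondary amine with a 1,3-diketone under azeotropic removal of water should give the tertiary enaminone (vinylogous amide), which has no N–H and can therefore lead to a pyranone and not to a pyridone.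

Step 3
Reactants: 3 palmitoyl Meldrum's acid; 5 (E)-4-(pyrrolidin-1-yl)pent-3-en-2-one
Product: 8 3-acetyl-2-methyl-6-pentadecyl-4H-pyran-4-one, via palmitoylketene 6 (not isolated), via acyclic C-acyl enaminone 7 (not isolated)
Conditions: 3 (1.3 equiv), PhMe, 110 °C, N2 sweep; then 1 M HCl wash
Reagents that add atoms: none
Why: Thermal retro-[4+2] fragmentation of the acyl Meldrum's acid releases acetone, CO2 and the acylketene, which should be C-acylated by the nucleophilic α-carbon of the enaminone, after which the enol oxygen of the new 1,3-diketone closes onto the amine-bearing carbon by addition–elimination (acylketene–enaminone pyranone annulation, a formal [4+2]), the nitrogen sweep carrying off pyrrolidine before it can intercept further ketene.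

Step 4
Reactants: 8 3-acetyl-2-methyl-6-pentadecyl-4H-pyran-4-one; 9 N,N-dimethylformamide dimethyl acetal
Product: 10 3-acetyl-2-[(E)-2-(dimethylamino)ethenyl]-6-pentadecyl-4H-pyran-4-one
Conditions: Me2NCH(OMe)2 (1.2 equiv), PhMe, 60 °C
Reagents that add atoms: none
Why: Aminomethylenation of an activated methyl group by an amide acetal (the enamine-forming half of a Leimgruber–Batcho sequence) should occur at the 2-methyl, the only C–H acidified vinylogously by both the C4 ring carbonyl and the acetyl carbonyl, while the acetyl methyl is activated by one carbonyl only and is deactivated further once the donor enamine is conjugated to it; the E alkene is the thermodynamic geometry.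

Step 5
Reactants: 10 3-acetyl-2-[(E)-2-(dimethylamino)ethenyl]-6-pentadecyl-4H-pyran-4-one
Product: 11 3-[1-(tert-butyldimethylsilyloxy)ethenyl]-2-[(E)-2-(dimethylamino)ethenyl]-6-pentadecyl-4H-pyran-4-one
Conditions: TBSOTf (1.15 equiv), Et3N (2 equiv), CH2Cl2, −78 to 0 °C; pentane, filtration, cold concentration; used crude
Reagents that add atoms: tert-butyldimethylsilyl trifluoromethanesulfonate, CC(C)(C)[Si](C)(C)OS(=O)(=O)C(F)(F)F
Why: Soft enolization of a methyl ketone with a silyl triflate and a tertiary amine should work because O-silylation of the acetyl oxygen is assisted by the push–pull enamine, the only α-hydrogens of the resulting cation are those of the acetyl methyl, and silylation at the ring carbonyl is reversible and returns 10 on work-up.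

Step 6
Reactants: 11 3-[1-(tert-butyldimethylsilyloxy)ethenyl]-2-[(E)-2-(dimethylamino)ethenyl]-6-pentadecyl-4H-pyran-4-one
Product: 13 5-(tert-butyldimethylsilyloxy)-2-pentadecyl-4H-chromen-4-one, via 7-(dimethylamino)-6,7-dihydrochromenone 12 (not isolated)
Conditions: PhMe (0.05 M, degassed), 110 °C, N2 sweep
Reagents that add atoms: none
Why: On heating, the C6=C5–C4a=C8a–C8=C7 triene of 11 should undergo a thermally allowed disrotatory 6π electrocyclization that forms the C6–C7 σ bond and closes the six-membered carbocyclic ring A as cyclohexadiene 12, in which C7 carries NMe2 next to the new C6 methylene; ring B is only weakly aromatic, so its C4a=C8a bond can serve as the central alkene. A 1,2-elimination of dimethylamine across C6–C7 then aromatizes ring A and makes the process irreversible, the closest known reaction type being the thermal electrocyclization–amine elimination of 1-amino-hexatrienes (dienamine benzannulation of ortho-acyl methyl heteroarenes). The C7 centre of 12 forms without control and is erased on aromatization, so no stereocontrol is required. The selectivity needed is constitutional, oxygen at C5 and the new bond at C6–C7, and the substrate fixes both because the silyloxyvinyl arm sits on C4a and the aminovinyl arm on C8a, whose double bond is locked cis inside ring B. The E enamine keeps NMe2 outside the closing termini, and the amino and silyloxy donors polarize C7 and C6 so that a stepwise Mukaiyama–Mannich closure, should trace acid intervene, would form the same bond and the same product.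

Step 7
Reactants: 13 5-(tert-butyldimethylsilyloxy)-2-pentadecyl-4H-chromen-4-one
Product: 14 5-hydroxy-2-pentadecyl-4H-chromen-4-one
Conditions: Bu4NF (1.1 equiv), AcOH (1.2 equiv), THF, 0 °C
Reagents that add atoms: none
Why: Fluoride desilylation of the aryl silyl ether is driven by the strong Si–F bond, and the acetic acid buffer protects the base-sensitive ring B while the freed C5 hydroxyl becomes hydrogen-bonded to the C4 carbonyl.

Compound list
1 | palmitoyl chloride (hexadecanoyl chloride) | CCCCCCCCCCCCCCCC(=O)Cl | starting material
2 | Meldrum's acid (2,2-dimethyl-1,3-dioxane-4,6-dione) | CC1(C)OC(=O)CC(=O)O1 | starting material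
3 | 5-(1-hydroxyhexadecylidene)-2,2-dimethyl-1,3-dioxane-4,6-dione (palmitoyl Meldrum's acid) | CCCCCCCCCCCCCCCC(O)=C1C(=O)OC(C)(C)OC1=O | intermediate
4 | acetylacetone (pentane-2,4-dione) | CC(=O)CC(C)=O | starting material
5 | (E)-4-(pyrrolidin-1-yl)pent-3-en-2-one | CC(=O)/C=C(\C)N1CCCC1 | intermediate
6 | palmitoylketene (3-oxooctadec-1-en-1-one; not isolated) | CCCCCCCCCCCCCCCC(=O)C=C=O | intermediate
7 | 3-acetyl-2-(pyrrolidin-1-yl)henicos-2-ene-4,6-dione (acyclic C-acyl enaminone; not isolated) | CCCCCCCCCCCCCCCC(=O)CC(=O)C(C(C)=O)=C(C)N1CCCC1 | intermediate
8 | 3-acetyl-2-methyl-6-pentadecyl-4H-pyran-4-one | CCCCCCCCCCCCCCCc1cc(=O)c(C(C)=O)c(C)o1 | intermediate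
9 | N,N-dimethylformamide dimethyl acetal | COC(OC)N(C)C | starting material
10 | 3-acetyl-2-[(E)-2-(dimethylamino)ethenyl]-6-pentadecyl-4H-pyran-4-one | CCCCCCCCCCCCCCCc1cc(=O)c(C(C)=O)c(/C=C/N(C)C)o1 | intermediate
11 | 3-[1-(tert-butyldimethylsilyloxy)ethenyl]-2-[(E)-2-(dimethylamino)ethenyl]-6-pentadecyl-4H-pyran-4-one (key-step precursor) | CCCCCCCCCCCCCCCc1cc(=O)c(C(=C)O[Si](C)(C)C(C)(C)C)c(/C=C/N(C)C)o1 | intermediate
12 | 5-(tert-butyldimethylsilyloxy)-7-(dimethylamino)-2-pentadecyl-6,7-dihydro-4H-chromen-4-one (racemic at C7; not isolated) | CCCCCCCCCCCCCCCC1=CC(=O)C2=C(O[Si](C)(C)C(C)(C)C)CC(N(C)C)C=C2O1 | intermediate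
13 | 5-(tert-butyldimethylsilyloxy)-2-pentadecyl-4H-chromen-4-one | CCCCCCCCCCCCCCCc1cc(=O)c2c(O[Si](C)(C)C(C)(C)C)cccc2o1 | intermediate
14 | 5-hydroxy-2-pentadecyl-4H-chromen-4-one | CCCCCCCCCCCCCCCc1cc(=O)c2c(O)cccc2o1 | target

Total step count: 7. Longest linear sequence: 6 steps (steps 1, 3, 4, 5, 6, 7 from palmitoyl chloride; equally steps 2 to 7 from acetylacetone).

Steps most likely to fail

Step 6. Hydrolytic or thermal loss of the silyl enol ether and oligomerization of the electron-rich triene may outrun ring closure. The closure also interrupts the pyranone conjugation for a moment and may be slow, and elimination of the amine from 12 may stall. The fallback gives up the pericyclic closure for an intramolecular aldol condensation that forms the same C6–C7 bond. It sets out from 11: aqueous HCl in THF at rt would cleave both the silyl enol ether and the enamine to the keto aldehyde 2-(3-acetyl-4-oxo-6-pentadecyl-4H-pyran-2-yl)acetaldehyde F1. Under the same acid on warming, or with piperidinium acetate in PhMe at 80 °C, the acetyl enol should add to the aldehyde carbon, and dehydration with tautomerization would aromatize ring A. The path comes back to the route at 14, so step 7 is not needed.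

Step 5. Silylation may go to the wrong site: the ring carbonyl oxygen, followed by deprotonation at the pentadecyl α-CH2, or the nucleophilic enamine carbon C8. The silyl enol ether may also be hydrolysed during isolation. The fallback uses the metal enolate itself as the C6 nucleophile and sets out from 10. LiN(SiMe3)2 (2.2 equiv) in THF at −78 °C to rt should deprotonate the acetyl methyl, and the lithium enolate would add to the aminovinyl carbon C7 in a 6-endo vinylogous addition–elimination (base-mediated enaminone benzannulation). Lithium dimethylamide is expelled and the phenoxide is protonated on work-up, so the path comes back to the route at 14; no new compound is made on the way (F0).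

Step 3. The pyrrolidine released on ring closure, or adventitious water, may capture the acylketene 6, or 6 may dimerize, before it meets the only moderately nucleophilic push–pull enaminone. The fallback assembles 8 without a ketene and sets out from acetylacetone 4.
- 1-Heptadecyne F2 (purchased) would be deprotonated with n-BuLi in THF at −78 °C and carboxylated with CO2 to octadec-2-ynoic acid F3.
- (COCl)2 with catalytic DMF in CH2Cl2 would give octadec-2-ynoyl chloride F4.
- C-acylation of 4 under soft enolization (MgCl2, pyridine, CH2Cl2, 0 °C) should give the triacylmethane 3-acetylhenicos-5-yne-2,4-dione F5.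
- The enol oxygen of F5 would add 6-endo-dig to the ynone (catalytic K2CO3, MeCN, rt) and close ring B.

The path comes back to the route at 8, and steps 1 and 2 fall away.

Further compounds
F1 | step 6 | 2-(3-acetyl-4-oxo-6-pentadecyl-4H-pyran-2-yl)acetaldehyde | CCCCCCCCCCCCCCCc1cc(=O)c(C(C)=O)c(CC=O)o1
F0 | step 5 | none | none
F2 | step 3 | 1-heptadecyne (purchased for the fallback) | CCCCCCCCCCCCCCCC#C
F3 | step 3 | octadec-2-ynoic acid | CCCCCCCCCCCCCCCC#CC(=O)O
F4 | step 3 | octadec-2-ynoyl chloride | CCCCCCCCCCCCCCCC#CC(=O)Cl
F5 | step 3 | 3-acetylhenicos-5-yne-2,4-dione | CCCCCCCCCCCCCCCC#CC(=O)C(C(C)=O)C(C)=O
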